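**Plan**
- Core locants are those of octahydronaphthalen-2(1H)-one: C1 carbinol, C2 ketone, C3 isopropylidene carbon, C4a/C8a ring fusion, C5 CH–CH3, C6 acyloxy carbon. Ring A = C4a–C5–C6–C7–C8–C8a; ring B = C1–C2–C3–C4–C4a–C8a.
- Retrosynthesis: cut the C6 ester, then C6–C7 and C4a–C8a together, which opens both rings to an acyclic C10 chain.
- Enabling feature: the C6 oxygen lies 1,3 to quaternary C4a, so C6/C5/C4a can be an enal (bis-electrophile); C8a–C8–C7 can be an allylsilane (bis-nucleophile: first C8a, then C7 as vinyl); the C1–O/C2=O pair next to C8a chelates the Lewis acid.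
- Forward: the chain is assembled from dimethylmaleic anhydride, a prenal imine, an alkoxyallylborane and allyltrimethylsilane. Ring B then ring A close in one flask, followed by dechlorination, esterification with a diynoic acid, MOM removal and Lindlar reduction.
- Stereochemistry: C1 from the Brown alkoxyallylboration; C8a, C4a, C5 and C6 relayed from C1 in the key step; the side-chain centre from (S)-pent-1-yn-3-ol; both Z alkenes from the final semihydrogenation.

Key step: step 10

Assumption: (S)-pent-1-yn-3-ol and (+)-Ipc2BOMe are taken as purchasable reagents.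

**Route**

Step 1
Reactants: 1 2,3-dimethylmaleic anhydride
Product: 2 3,4-dimethylfuran-2(5H)-one
Conditions: NaBH4, THF, 0 °C → rt; 2 M HCl
Reagents that add atoms: none
Why: Borohydride reduction of a cyclic anhydride stops at the lactone, the substrate is symmetric so there is no regiochemical issue, and the ring fixes the later Z geometry.

Step 2
Reactants: 2 3,4-dimethylfuran-2(5H)-one
Product: 3 ethyl (2Z)-4-bromo-2,3-dimethylbut-2-enoate
Conditions: HBr (g), EtOH, 0 °C → rt
Reagents that add atoms: hydrogen bromide, Br; ethanol, CCO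
Why: Acid-promoted lactone opening by ethanol with conversion of the allylic oxygen into bromide (known for butyrolactones) should keep ester and CH2Br cis as in the ring.

Step 3
Reactants: 4 3-methylbut-2-enal; 5 cyclohexylamine
Product: 6 (E)-N-cyclohexyl-3-methylbut-2-en-1-imine
Conditions: K2CO3, Et2O, 0 °C → rt
Reagents that add atoms: none
Why: Simple condensation of an enal with a primary amine gives the 1-azadiene needed for metalation.

Step 4
Reactants: 6 (E)-N-cyclohexyl-3-methylbut-2-en-1-imine; 3 ethyl (2Z)-4-bromo-2,3-dimethylbut-2-enoate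
Product: 9 ethyl (2Z)-5-formyl-2,3,6-trimethylhepta-2,5-dienoate, via alkylated imine 7 (not isolated), via deconjugated aldehyde 8 (not isolated)
Conditions: LiN(i-Pr)2, THF, −78 °C; add 3, −78 → −30 °C; aq. oxalic acid, rt; Et3N (cat.), CH2Cl2
Reagents that add atoms: water, O
Why: Deconjugative α-alkylation of a metalated unsaturated aldimine by the allylic bromide (SN2), then imine hydrolysis and base-mediated migration of the double bond into conjugation, should give the isopropylidene aldehyde.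

Step 5
Reactants: 10 prop-2-en-1-ol
Product: 11 3-(methoxymethoxy)prop-1-ene
Conditions: MOMCl, i-Pr2NEt, CH2Cl2, 0 °C → rt
Reagents that add atoms: chloromethyl methyl ether, COCCl
Why: Standard O-alkylation gives the allyl MOM ether needed for the alkoxyallylborane.

Step 6
Reactants: 9 ethyl (2Z)-5-formyl-2,3,6-trimethylhepta-2,5-dienoate; 11 3-(methoxymethoxy)prop-1-ene
Product: 14 ethyl (2Z)-5-[(1S,2S)-1-hydroxy-2-(methoxymethoxy)but-3-en-1-yl]-2,3,6-trimethylhepta-2,5-dienoate, via allylborane 12 (not isolated), via borinate ester 13 (not isolated)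
Conditions: 11, s-BuLi, THF, −78 °C; (+)-Ipc2BOMe; BF3·OEt2; 9, −78 °C; NaOH, H2O2, 0 °C → rt
Reagents that add atoms: none
Why: Brown γ-alkoxyallylboration through a chair transition state: the Z enol ether gives the syn pair, and the isopinocampheyl antipode chosen for Re-face attack sets the 2S ether carbon (future C1); the antipodal borane would give the enantiomeric series, and the carbinol centre is oxidised later.

Step 7
Reactants: 14 ethyl (2Z)-5-[(1S,2S)-1-hydroxy-2-(methoxymethoxy)but-3-en-1-yl]-2,3,6-trimethylhepta-2,5-dienoate; 15 allyltrimethylsilane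
Product: 16 ethyl (2Z)-5-[(1S,2S,3E)-1-hydroxy-2-(methoxymethoxy)-5-(trimethylsilyl)pent-3-en-1-yl]-2,3,6-trimethylhepta-2,5-dienoate
Conditions: second-generation Grubbs catalyst (5 mol%), 15 (4 equiv), CH2Cl2, 40 °C
Reagents that add atoms: none
Why: Olefin cross-metathesis of the only monosubstituted alkene with excess allylsilane should give mainly the E allylsilane; the tetrasubstituted alkenes are inert.

Step 8
Reactants: 16 ethyl (2Z)-5-[(1S,2S,3E)-1-hydroxy-2-(methoxymethoxy)-5-(trimethylsilyl)pent-3-en-1-yl]-2,3,6-trimethylhepta-2,5-dienoate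
Product: 17 (2Z)-5-[(1S,2S,3E)-1-hydroxy-2-(methoxymethoxy)-5-(trimethylsilyl)pent-3-en-1-yl]-2,3,6-trimethylhepta-2,5-dien-1-ol
Conditions: i-Bu2AlH (4 equiv), CH2Cl2, −78 → −40 °C; aq. potassium sodium tartrate
Reagents that add atoms: none
Why: Hydride reduction of the conjugated ester gives the allylic alcohol by 1,2-reduction without touching the MOM ether, allylsilane or alkene geometry.

Step 9
Reactants: 17 (2Z)-5-[(1S,2S,3E)-1-hydroxy-2-(methoxymethoxy)-5-(trimethylsilyl)pent-3-en-1-yl]-2,3,6-trimethylhepta-2,5-dien-1-ol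
Product: 18 (2Z,7S,8E)-7-(methoxymethoxy)-2,3-dimethyl-6-oxo-5-(propan-2-ylidene)-10-(trimethylsilyl)deca-2,8-dienal
Conditions: Dess–Martin periodinane (2.5 equiv), NaHCO3, CH2Cl2, 0 °C → rt
Reagents that add atoms: none
Why: Buffered Dess–Martin oxidation converts both hydroxyls (to enal and enone) under neutral conditions that should spare the allylsilane and the base-sensitive α-alkoxy ketone centre.

Step 10
Reactants: 18 (2Z,7S,8E)-7-(methoxymethoxy)-2,3-dimethyl-6-oxo-5-(propan-2-ylidene)-10-(trimethylsilyl)deca-2,8-dienal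
Product: 20 (1S,4aR,5R,6R,8aR)-8-chloro-6-hydroxy-1-(methoxymethoxy)-4a,5-dimethyl-3-(propan-2-ylidene)octahydronaphthalen-2(1H)-one, via keto aldehyde 19 (not isolated)
Conditions: TiCl4 (3 equiv), CH2Cl2, −78 °C; then i-PrOH (1 equiv), −78 → −30 °C; aq. NaHCO3
Reagents that add atoms: titanium tetrachloride, Cl[Ti](Cl)(Cl)Cl
Why: Proposed new method: TiCl4 on the enal oxygen makes C4a electrophilic, the allylsilane attacks it through its γ carbon C8a (anti SE2', loss of Me3SiCl) to close ring B and leave a titanium enolate and a C8=C7 vinyl group, the added i-PrOH (HCl with TiCl4) protonates the enolate at C5 to the Ti-bound aldehyde 19, and its carbonyl carbon C6 is then attacked by the terminal vinyl carbon C7 with chloride capture at C8 to close ring A. The closest known reaction types are the intramolecular Hosomi–Sakurai conjugate allylation of enones and the Lewis-acid halo-Prins carbocyclisation of alkenyl aldehydes; running both on one substrate in one flask with a proton relay is the untested part. Ring B closes 6-exo-trig at the enal C=C, and ring A closes 6-endo-trig at the vinyl group (6-exo at the C=O). C8a is set by C1: the five-membered TiCl4 chelate of the C2 ketone and the C1 ether oxygen holds the C1–O bond pseudo-equatorial and the (E)-allyl arm takes the equatorial place trans to it, and C4a follows because the enal arm also prefers the equatorial place (methyl axial), which makes the ring fusion trans. C5 is an epimerisable aldehyde α-centre, so the epimer with equatorial methyl should be drained through the chair Prins transition state, C6 carries its Ti-bound oxygen equatorially in that chair, and the C8 chloride centre is uncontrolled and is deleted in step 11. The step needs 1,4- over 1,2-addition and ring B before ring A, which the tether secures (C8a reaches C4a in a six-membered ring but the formyl carbon only in an eight-membered one), and it needs the C2 enone to stay out, which its tetrasubstituted β carbon (5-endo for C8a) secures.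

Step 11
Reactants: 20 (1S,4aR,5R,6R,8aR)-8-chloro-6-hydroxy-1-(methoxymethoxy)-4a,5-dimethyl-3-(propan-2-ylidene)octahydronaphthalen-2(1H)-one
Product: 21 (1S,4aR,5R,6R,8aR)-6-hydroxy-1-(methoxymethoxy)-4a,5-dimethyl-3-(propan-2-ylidene)octahydronaphthalen-2(1H)-one
Conditions: Bu3SnH, AIBN (cat.), toluene, 100 °C
Reagents that add atoms: none
Why: Tin hydride radical-chain reduction of the secondary C–Cl bond removes the only uncontrolled centre; no other stereocentre is adjacent to the radical in a way that could invert.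

Step 12
Reactants: 22 (S)-pent-1-yn-3-ol
Product: 25 tert-butyl (4S)-4-hydroxyhex-2-ynoate, via silyl ether 23 (not isolated), via silylated ynoate 24 (not isolated)
Conditions: n-BuLi (1 equiv), THF, −78 °C; Me3SiCl; n-BuLi (1 equiv), −78 °C; Boc2O; aq. citric acid, MeOH
Reagents that add atoms: di-tert-butyl dicarbonate, CC(C)(C)OC(=O)OC(=O)OC(C)(C)C
Why: Transient O-silylation, acetylide formation and C-acylation with Boc2O, then mild acid cleavage of the silyl ether, should give the hydroxy ynoate without touching the carbinol centre.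

Step 13
Reactants: 25 tert-butyl (4S)-4-hydroxyhex-2-ynoate; 26 hex-2-ynoic acid
Product: 27 tert-butyl (4S)-4-(hex-2-ynoyloxy)hex-2-ynoate
Conditions: DCC, DMAP (cat.), CH2Cl2, 0 °C
Reagents that add atoms: none
Why: Steglich esterification acylates the hydroxyl with retention, since the C–O bond of the stereocentre is not broken.

Step 14
Reactants: 27 tert-butyl (4S)-4-(hex-2-ynoyloxy)hex-2-ynoate
Product: 28 (4S)-4-(hex-2-ynoyloxy)hex-2-ynoic acid
Conditions: CF3CO2H, CH2Cl2, 0 °C → rt
Reagents that add atoms: none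
Why: Acidolysis of the tert-butyl ester (loss of isobutene) frees the acid and leaves the secondary propargylic ester and both alkynes intact.

Step 15
Reactants: 21 (1S,4aR,5R,6R,8aR)-6-hydroxy-1-(methoxymethoxy)-4a,5-dimethyl-3-(propan-2-ylidene)octahydronaphthalen-2(1H)-one; 28 (4S)-4-(hex-2-ynoyloxy)hex-2-ynoic acid
Product: 29 (1S,4aR,5R,6R,8aR)-1-(methoxymethoxy)-4a,5-dimethyl-2-oxo-3-(propan-2-ylidene)decahydronaphthalen-6-yl (4S)-4-(hex-2-ynoyloxy)hex-2-ynoate
Conditions: DCC, DMAP (0.1 equiv), CH2Cl2, −20 → 0 °C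
Reagents that add atoms: none
Why: Steglich esterification of the only free hydroxyl (equatorial C6–OH) proceeds with retention at C6; the alkyne oxidation level avoids the Z→E isomerisation that acylation with Z-enoic acids risks.

Step 16
Reactants: 29 (1S,4aR,5R,6R,8aR)-1-(methoxymethoxy)-4a,5-dimethyl-2-oxo-3-(propan-2-ylidene)decahydronaphthalen-6-yl (4S)-4-(hex-2-ynoyloxy)hex-2-ynoate
Product: 30 (1S,4aR,5R,6R,8aR)-1-hydroxy-4a,5-dimethyl-2-oxo-3-(propan-2-ylidene)decahydronaphthalen-6-yl (4S)-4-(hex-2-ynoyloxy)hex-2-ynoate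
Conditions: Me2BBr, CH2Cl2, −78 °C; aq. NaHCO3
Reagents that add atoms: none
Why: Dimethylboron bromide cleaves MOM ethers at low temperature by acetal exchange, conditions under which esters and the enone should survive and C1 is not epimerised.

Step 17
Reactants: 30 (1S,4aR,5R,6R,8aR)-1-hydroxy-4a,5-dimethyl-2-oxo-3-(propan-2-ylidene)decahydronaphthalen-6-yl (4S)-4-(hex-2-ynoyloxy)hex-2-ynoate
Product: 31 (1S,4aR,5R,6R,8aR)-1-hydroxy-4a,5-dimethyl-2-oxo-3-(propan-2-ylidene)decahydronaphthalen-6-yl (2Z,4S)-4-[(2Z)-hex-2-enoyloxy]hex-2-enoate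
Conditions: H2 (1 atm), Pd/CaCO3 poisoned with Pb(OAc)2, quinoline, EtOAc, rt
Reagents that add atoms: none
Why: Lindlar semihydrogenation adds H2 syn to both ynoates and so sets both Z alkenes; the tetrasubstituted enone alkene should not be reduced.

**Compound list**
1 | 2,3-dimethylmaleic anhydride | CC1=C(C)C(=O)OC1=O | starting material
2 | 3,4-dimethylfuran-2(5H)-one | CC1=C(C)C(=O)OC1 | intermediate
3 | ethyl (2Z)-4-bromo-2,3-dimethylbut-2-enoate | CCOC(=O)/C(C)=C(C)\CBr | intermediate
4 | 3-methylbut-2-enal | CC(C)=CC=O | starting material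
5 | cyclohexylamine | NC1CCCCC1 | starting material
6 | (E)-N-cyclohexyl-3-methylbut-2-en-1-imine | CC(C)=C/C=N/C1CCCCC1 | intermediate
7 | ethyl (2Z)-5-[(E)-(cyclohexylimino)methyl]-2,3,6-trimethylhepta-2,6-dienoate (racemic at C5, not isolated) | CCOC(=O)/C(C)=C(C)\CC(/C=N/C1CCCCC1)C(C)=C | intermediate
8 | ethyl (2Z)-5-formyl-2,3,6-trimethylhepta-2,6-dienoate (racemic at C5, not isolated) | CCOC(=O)/C(C)=C(C)\CC(C=O)C(C)=C | intermediate
9 | ethyl (2Z)-5-formyl-2,3,6-trimethylhepta-2,5-dienoate | CCOC(=O)/C(C)=C(C)\CC(C=O)=C(C)C | intermediate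
10 | prop-2-en-1-ol | C=CCO | starting material
11 | 3-(methoxymethoxy)prop-1-ene | C=CCOCOC | intermediate
12 | [(2Z)-3-(methoxymethoxy)prop-2-en-1-yl]diisopinocampheylborane, Ipc groups from (+)-Ipc2BOMe (not isolated) | COCO/C=C\CB([C@H]1C[C@H]2C[C@@H]([C@@H]1C)C2(C)C)[C@H]1C[C@H]2C[C@@H]([C@@H]1C)C2(C)C | intermediate
13 | diisopinocampheylborinate ester of 14 (not isolated) | CCOC(=O)/C(C)=C(C)\CC(=C(C)C)[C@H](OB([C@H]1C[C@H]2C[C@@H]([C@@H]1C)C2(C)C)[C@H]1C[C@H]2C[C@@H]([C@@H]1C)C2(C)C)[C@@H](OCOC)C=C | intermediate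
14 | ethyl (2Z)-5-[(1S,2S)-1-hydroxy-2-(methoxymethoxy)but-3-en-1-yl]-2,3,6-trimethylhepta-2,5-dienoate | CCOC(=O)/C(C)=C(C)\CC(=C(C)C)[C@H](O)[C@@H](OCOC)C=C | intermediate
15 | allyltrimethylsilane | C=CC[Si](C)(C)C | starting material
16 | ethyl (2Z)-5-[(1S,2S,3E)-1-hydroxy-2-(methoxymethoxy)-5-(trimethylsilyl)pent-3-en-1-yl]-2,3,6-trimethylhepta-2,5-dienoate | CCOC(=O)/C(C)=C(C)\CC(=C(C)C)[C@H](O)[C@@H](OCOC)/C=C/C[Si](C)(C)C | intermediate
17 | (2Z)-5-[(1S,2S,3E)-1-hydroxy-2-(methoxymethoxy)-5-(trimethylsilyl)pent-3-en-1-yl]-2,3,6-trimethylhepta-2,5-dien-1-ol | OC/C(C)=C(C)\CC(=C(C)C)[C@H](O)[C@@H](OCOC)/C=C/C[Si](C)(C)C | intermediate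
18 | (2Z,7S,8E)-7-(methoxymethoxy)-2,3-dimethyl-6-oxo-5-(propan-2-ylidene)-10-(trimethylsilyl)deca-2,8-dienal | O=C/C(C)=C(C)\CC(=C(C)C)C(=O)[C@@H](OCOC)/C=C/C[Si](C)(C)C | intermediate
19 | 2-[(1S,2R,3S)-2-ethenyl-3-(methoxymethoxy)-1-methyl-4-oxo-5-(propan-2-ylidene)cyclohexyl]propanal (epimers at C2 of the propanal, not isolated) | C=C[C@H]1[C@H](OCOC)C(=O)C(=C(C)C)C[C@]1(C)C(C)C=O | intermediate
20 | (1S,4aR,5R,6R,8aR)-8-chloro-6-hydroxy-1-(methoxymethoxy)-4a,5-dimethyl-3-(propan-2-ylidene)octahydronaphthalen-2(1H)-one (C8 epimers) | O[C@@H]1CC(Cl)[C@H]2[C@H](OCOC)C(=O)C(=C(C)C)C[C@]2(C)[C@H]1C | intermediate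
21 | (1S,4aR,5R,6R,8aR)-6-hydroxy-1-(methoxymethoxy)-4a,5-dimethyl-3-(propan-2-ylidene)octahydronaphthalen-2(1H)-one | O[C@@H]1CC[C@H]2[C@H](OCOC)C(=O)C(=C(C)C)C[C@]2(C)[C@H]1C | intermediate
22 | (S)-pent-1-yn-3-ol | CC[C@H](O)C#C | starting material
23 | trimethyl{[(3S)-pent-1-yn-3-yl]oxy}silane (not isolated) | CC[C@H](O[Si](C)(C)C)C#C | intermediate
24 | tert-butyl (4S)-4-(trimethylsilyloxy)hex-2-ynoate (not isolated) | CC[C@H](O[Si](C)(C)C)C#CC(=O)OC(C)(C)C | intermediate
25 | tert-butyl (4S)-4-hydroxyhex-2-ynoate | CC[C@H](O)C#CC(=O)OC(C)(C)C | intermediate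
26 | hex-2-ynoic acid | CCCC#CC(=O)O | starting material
27 | tert-butyl (4S)-4-(hex-2-ynoyloxy)hex-2-ynoate | CCCC#CC(=O)O[C@@H](CC)C#CC(=O)OC(C)(C)C | intermediate
28 | (4S)-4-(hex-2-ynoyloxy)hex-2-ynoic acid | CCCC#CC(=O)O[C@@H](CC)C#CC(=O)O | intermediate
29 | (1S,4aR,5R,6R,8aR)-1-(methoxymethoxy)-4a,5-dimethyl-2-oxo-3-(propan-2-ylidene)decahydronaphthalen-6-yl (4S)-4-(hex-2-ynoyloxy)hex-2-ynoate | CCCC#CC(=O)O[C@H](C#CC(=O)O[C@@H]1CC[C@H]2[C@H](OCOC)C(=O)C(=C(C)C)C[C@]2(C)[C@H]1C)CC | intermediate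
30 | (1S,4aR,5R,6R,8aR)-1-hydroxy-4a,5-dimethyl-2-oxo-3-(propan-2-ylidene)decahydronaphthalen-6-yl (4S)-4-(hex-2-ynoyloxy)hex-2-ynoate | CCCC#CC(=O)O[C@H](C#CC(=O)O[C@@H]1CC[C@H]2[C@H](O)C(=O)C(=C(C)C)C[C@]2(C)[C@H]1C)CC | intermediate
31 | (1S,4aR,5R,6R,8aR)-1-hydroxy-4a,5-dimethyl-2-oxo-3-(propan-2-ylidene)decahydronaphthalen-6-yl (2Z,4S)-4-[(2Z)-hex-2-enoyloxy]hex-2-enoate | CCC/C=C\C(=O)O[C@H](/C=C\C(=O)O[C@@H]1CC[C@H]2[C@H](O)C(=O)C(=C(C)C)C[C@]2(C)[C@H]1C)CC | target

**Totals**
Total step count: 17. Longest linear sequence: 12 steps (1, 2, 4, 6, 7, 8, 9, 10, 11, 15, 16, 17).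

**Steps most likely to fail**

1. Step 10 (Proposed new method). The sequence may stall after the conjugate allylation; the ring A closure may be diverted by hydride shift or proton loss at the C8 cation; the MOM ether may be lost under the Lewis acid; facial control at C8a may be incomplete. Fallback with known chemistry, from 18 back to 21: only the conjugate allylation is run on 18 (TiCl4, CH2Cl2, −78 °C, aqueous quench), and keto aldehyde 19 is isolated. Wacker oxidation (PdCl2, CuCl, O2, DMF/H2O) of its vinyl group should give the methyl ketone 2-[(1R,2R,3S)-2-acetyl-3-(methoxymethoxy)-1-methyl-4-oxo-5-(propan-2-ylidene)cyclohexyl]propanal F1. Intramolecular aldol addition of the methyl ketone to the aldehyde (pyrrolidinium acetate, or Ba(OH)2 at 0 °C), under equilibrating conditions that favour the all-equatorial ring A, should close the C6–C7 bond to (1S,4aR,5R,6R,8aR)-6-hydroxy-1-(methoxymethoxy)-4a,5-dimethyl-3-(propan-2-ylidene)octahydronaphthalene-2,8-dione F2. The unconjugated C8 ketone is converted selectively into its tosylhydrazone, the C8 (4-methylbenzenesulfonyl)hydrazone of F2, F3 (TsNHNH2, EtOH), which is reduced with catecholborane and then NaOAc to 21. Step 11 is then not needed.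

2. Step 4. The aza-dienyl anion may alkylate at the γ carbon, attack the ester, or deprotonate the bromo ester. Fallback, from 3 back to 17: the lithium anion of commercial 3-methylbut-2-enenitrile (LiN(i-Pr)2, THF, −78 °C) is alkylated by 3 at its α carbon (deconjugative alkylation of an unsaturated nitrile) to give ethyl (2Z)-5-cyano-2,3,6-trimethylhepta-2,6-dienoate F4. Excess i-Bu2AlH (−78 °C), aqueous acid and then Et3N reduce the nitrile to the aldehyde and the ester to the alcohol and move the alkene into conjugation, giving 2-[(2Z)-4-hydroxy-2,3-dimethylbut-2-en-1-yl]-3-methylbut-2-enal F5. Alkoxyallylboration as in step 6 (one extra equivalent of borane for the free hydroxyl) gives (2Z)-5-[(1S,2S)-1-hydroxy-2-(methoxymethoxy)but-3-en-1-yl]-2,3,6-trimethylhepta-2,5-dien-1-ol F6. Cross-metathesis with 15 as in step 7 gives 17; steps 4 and 8 are bypassed.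

3. Step 16. Cleavage of the acetal on the fully acylated compound may be accompanied by attack of the boron halide on the propargylic ester or the ynoates. Fallback, from 21 back to 30: the MOM ether is removed before acylation (HCl, MeOH, 40 °C) to give the diol (1S,4aR,5R,6R,8aR)-1,6-dihydroxy-4a,5-dimethyl-3-(propan-2-ylidene)octahydronaphthalen-2(1H)-one F7. The unhindered equatorial C6 hydroxyl is then esterified selectively with 28 (DCC, DMAP cat., −20 °C) to give 30 directly; the C1 hydroxyl is an internally hydrogen-bonded α-ketol flanked by the ring fusion and should react far more slowly.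

Further compounds
F1 | step 10 | 2-[(1R,2R,3S)-2-acetyl-3-(methoxymethoxy)-1-methyl-4-oxo-5-(propan-2-ylidene)cyclohexyl]propanal | CC(=O)[C@H]1[C@H](OCOC)C(=O)C(=C(C)C)C[C@]1(C)C(C)C=O
F2 | step 10 | (1S,4aR,5R,6R,8aR)-6-hydroxy-1-(methoxymethoxy)-4a,5-dimethyl-3-(propan-2-ylidene)octahydronaphthalene-2,8-dione | O[C@@H]1CC(=O)[C@H]2[C@H](OCOC)C(=O)C(=C(C)C)C[C@]2(C)[C@H]1C
F3 | step 10 | C8 (4-methylbenzenesulfonyl)hydrazone of F2 | O[C@@H]1CC(=NNS(=O)(=O)c3ccc(C)cc3)[C@H]2[C@H](OCOC)C(=O)C(=C(C)C)C[C@]2(C)[C@H]1C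
F4 | step 4 | ethyl (2Z)-5-cyano-2,3,6-trimethylhepta-2,6-dienoate | CCOC(=O)/C(C)=C(C)\CC(C#N)C(C)=C
F5 | step 4 | 2-[(2Z)-4-hydroxy-2,3-dimethylbut-2-en-1-yl]-3-methylbut-2-enal | OC/C(C)=C(C)\CC(C=O)=C(C)C
F6 | step 4 | (2Z)-5-[(1S,2S)-1-hydroxy-2-(methoxymethoxy)but-3-en-1-yl]-2,3,6-trimethylhepta-2,5-dien-1-ol | OC/C(C)=C(C)\CC(=C(C)C)[C@H](O)[C@@H](OCOC)C=C
F7 | step 16 | (1S,4aR,5R,6R,8aR)-1,6-dihydroxy-4a,5-dimethyl-3-(propan-2-ylidene)octahydronaphthalen-2(1H)-one | O[C@@H]1CC[C@H]2[C@H](O)C(=O)C(=C(C)C)C[C@]2(C)[C@H]1C
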